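Readings and results were computed from invented constants.

You asked me for a quick number on 3 questions, with the hunch that the Thursday's flask, charged so much thinner, needed an experiment of its own, but I found that its ratio of reagent to starting material was the Sunday's, and that made the number cheap.

all flasks: catalyst 1.50 mM
- Sunday's: starting material 300 mM; reagent 600 mM
- Wednesday's: starting material 180 mM; reagent 480 mM
- Friday's: starting material 300 mM; reagent 300 mM
- Thursday's: starting material 120 mM; reagent 240 mM; time 12 min

| run | time / min | [product] / mM |
|---|---|---|
| Sunday's run | 0.91 | 81.0 |
| Sunday's run | 2.8 | 169.1 |
| Sunday's run | 5.3 | 224.7 |
| Sunday's run | 8.4 | 259.1 |
| Sunday's run | 12 | 277.5 |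
| Wednesday's run | 0.91 | 42.8 |
| Wednesday's run | 2.8 | 94.1 |
| Wednesday's run | 5.3 | 130.2 |
| Wednesday's run | 8.4 | 151.2 |
| Wednesday's run | 12 | 164.7 |
| Friday's run | 0.91 | 44.3 |
| Friday's run | 2.8 | 100.9 |
| Friday's run | 5.3 | 147.5 |
| Friday's run | 8.4 | 178.0 |
| Friday's run | 12 | 202.8 |

(scatter of a reading: 0.9 mM)

- how the opening rate goes with [starting material] round the charge of the Sunday's run: the exponent of the rate at two percent of starting material gone to product (one fixed amount of product, the same in the runs compared)
- how the opening rate goes with [reagent] round the charge of the Sunday's run: the exponent of the rate at two percent of starting material gone to product
- product in the Thursday's run at 12 min, as a share of the starting material charged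

- Overall: starting material + reagent -> product, with catalyst as catalyst.
- Constant volume, constant temperature.
- Readings of a species count what is bound in complexes too.
- An order is taken over about fifteen percent of the charge, up and down.

I worked in fractions of the charge and took as my clock the logarithm of the fraction of reagent left over the fraction of starting material left, divided by the reagent's excess in units of the starting material charged; at equal charges this clock becomes turned over unturned, and for a rate first order in each partner it rises in step with charge times time. At 5.3 min the Sunday's run, where starting material is the limiting reagent, had turned 74.9%, and up to that reading the clock had risen on average by 0.172 /min; this rise per minute at the Sunday's charge, the pace, is what I carried.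

Scaled to that charge, the Wednesday's pace stood at 1.06 of it and the Friday's, with its reagent halved, at 1.06, so I committed to both orders near one. The Thursday's 12 min then read 0.827 on the clock, which is the Sunday's run at 4.80 min, and that gave me 72.0%.

The forecast, which judged “both orders are near 1”, gave 0.97 (0.85 to 1.08) for the order in starting material and 0.98 (0.87 to 1.08) for the order in reagent, with 73.2% (70.5% to 75.5%) for the Thursday's share, higher than mine.

The simulation gave 1.0 for the order in starting material, 0.96 for the order in reagent and 74.4% for the Thursday's share, so my orders near one held and my share lay 2.4 percentage points below it.

    catalyst + reagent ⇌ catalyst-reagent complex, settled at all times (0.3530 /M)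
    catalyst-reagent complex + starting material → product + catalyst (437.4 /M/min)
    starting material + reagent → product (0.4848 /M/min)
    catalyst + product ⇌ catalyst-product complex, settled at all times (11.10 /M)

The Thursday's result reads 0.898 on the clock, against my 0.827. Carried to the Friday's run, where equal charges put half conversion at clock reading one, the pace gave 5.81 min, and that run took 5.55 min. The Thursday's share rested on the direct conversion of starting material and reagent, without catalyst: with that step taken out of the Thursday's run, product at 12 min fell from 74.4% to 36.1%.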